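**Retrosynthetic overview**

- The plan rests on the single benzene ring of the target: C2–OMe, C4–OMe and the C6 tricosyl chain are mutually meta, the alternating pattern of an acetate-derived alkylresorcinol, and C1–OH sits between C6 and C2, where a folded tetraketide carries its carboxyl carbon.
- C1–OH comes from C1–CHO by Baeyer–Villiger (Dakin-type) oxidation and formate cleavage; the aldehyde comes from the C1 ester of dimethyl ether 8, made from resorcylate 7.
- The ring is formed once, in step 3, by aldol folding of open-chain methyl 3,5,7-trioxotriacontanoate 5: chain C2 bonds to chain C7 (arene C1–C6).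
- 5 comes from the trianion of methyl 3,5-dioxohexanoate 3 and methyl tetracosanoate 4; 3 comes from the acetylacetone dianion and dimethyl carbonate.

Key step: step 3

Remark: the target has no stereocentre. Ring numbering follows the phenol name (C1 OH, C2 and C4 OMe, C6 tricosyl); chain numbering of 5 starts at the ester carbon.

**Step 1**
Reactants: 1 acetylacetone; 2 dimethyl carbonate
Product: 3 methyl 3,5-dioxohexanoate
Conditions: 1 (2.1 equiv), LiN(iPr)2 (4.2 equiv), THF, −78 → 0 °C; then 2 (1.0 equiv), −78 °C → rt; cold dilute HCl; distillation
Reagents that add atoms: none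
Why: Claisen-type C-acylation of a β-diketone dianion at its terminal carbanion, the most basic and nucleophilic site, with the product diketo ester deprotonated at once by the second equivalent of dianion so that its ester is shielded from a second addition.

**Step 2**
Reactants: 3 methyl 3,5-dioxohexanoate; 4 methyl tetracosanoate
Product: 5 methyl 3,5,7-trioxotriacontanoate
Conditions: 3 (2.2 equiv), LiN(iPr)2 (6.6 equiv), THF, 0 °C; then 4 (1.0 equiv) in THF, 0 °C → rt; cold 1 M HCl to pH 3–4; used promptly
Reagents that add atoms: none
Why: Claisen acylation of the trianion of the 3,5-diketo ester at its terminal C6 carbanion, the only localised nucleophilic site, while the ester of 3 is masked as its own enolate and the excess trianion takes up the acidic proton of the new 1,3-diketone.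

**Step 3**
Reactants: 5 methyl 3,5,7-trioxotriacontanoate
Product: 7 methyl 2,4-dihydroxy-6-tricosylbenzoate, via aldol carbinol 6 (not isolated)
Conditions: K2CO3 (2.5 equiv), MeOH/THF 1:1, rt, Ar; then HCl in MeOH to pH 1, rt → 40 °C
Reagents that add atoms: none
Why: Carbonate reversibly ionises the polycarbonyl chain, and the C2 carbon, acidified by both the ester and the C3 ketone, adds to the C7 ketone to give cyclic carbinol 6; acid then eliminates water and the C3 and C5 carbonyls enolise, which makes the sequence irreversible and delivers the arene. The closest known reaction type is the biomimetic intramolecular aldol condensation of 3,5,7-triketo esters to 6-substituted β-resorcylates under mild base. The six-membered carbocycle (chain C2 to C7) closes by 6-exo-trig attack on the C7 carbonyl, 6-(enolendo) with respect to the C2=C3 enolate and 6-(enolexo) with respect to the ester enolate form, both allowed. The two stereocentres of 6 form without control and are erased on aromatisation, so none remains. The step must prefer this aldol over Claisen closure of C6 onto the ester (acylphloroglucinol), over O-lactonisation (pyrone) and over aldol attack of the singly activated C8 on C3. A weak base in methanol without a chelating magnesium counter-ion, the far higher acidity of C2 than C8, the low electrophilicity of the enolate-conjugated ester against the C7 ketone, and acid added only after ring closure should secure it.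

**Step 4**
Reactants: 7 methyl 2,4-dihydroxy-6-tricosylbenzoate
Product: 8 methyl 2,4-dimethoxy-6-tricosylbenzoate
Conditions: MeI (5 equiv), K2CO3 (4 equiv), DMF/THF, 50 °C
Reagents that add atoms: iodomethane, CI
Why: Williamson O-methylation of both phenoxides, the hydrogen-bonded C2 hydroxyl being the slower one and therefore driven by excess MeI and warming in a dipolar solvent, with the hindered methyl ester untouched.

**Step 5**
Reactants: 8 methyl 2,4-dimethoxy-6-tricosylbenzoate
Product: 9 (2,4-dimethoxy-6-tricosylphenyl)methanol
Conditions: LiAlH4 (2 equiv), THF, 0 °C → reflux; H2O/aq. NaOH work-up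
Reagents that add atoms: none
Why: Hydride reduction of the ester to the primary benzylic alcohol, the small AlH4− ion reaching the doubly ortho-substituted carbonyl at reflux while aryl methyl ethers and the alkyl chain are inert.

**Step 6**
Reactants: 9 (2,4-dimethoxy-6-tricosylphenyl)methanol
Product: 10 2,4-dimethoxy-6-tricosylbenzaldehyde
Conditions: activated MnO2 (10 equiv), CH2Cl2, rt
Reagents that add atoms: none
Why: Heterogeneous MnO2 oxidation is selective for the electron-rich benzylic alcohol, stops at the aldehyde and runs under neutral conditions that spare the acid-labile benzylic position.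

**Step 7**
Reactants: 10 2,4-dimethoxy-6-tricosylbenzaldehyde
Product: 11 2,4-dimethoxy-6-tricosylphenyl formate
Conditions: mCPBA (1.3 equiv), CH2Cl2, 0 °C → rt; aq. Na2S2O3/NaHCO3 wash
Reagents that add atoms: meta-chloroperoxybenzoic acid (mCPBA), OOC(=O)c1cccc(Cl)c1
Why: Baeyer–Villiger oxidation in its Dakin-type form, in which the electron-rich 2,4-dimethoxy-6-alkylaryl group of the Criegee adduct migrates in preference to hydride, so the former carboxyl carbon leaves the ring as a formate and C1 gains its oxygen.

**Step 8**
Reactants: 11 2,4-dimethoxy-6-tricosylphenyl formate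
Product: 12 2,4-dimethoxy-6-tricosylphenol
Conditions: K2CO3 (0.2 equiv), degassed MeOH/THF, rt; aq. NH4Cl
Reagents that add atoms: none
Why: Base-catalysed transesterification of the aryl formate with methanol, fast because the phenoxide is a good leaving group, leaves the methyl ethers intact and should release the target phenol.

**Compound list**

1 | acetylacetone (pentane-2,4-dione) | CC(=O)CC(C)=O | starting material
2 | dimethyl carbonate | COC(=O)OC | starting material
3 | methyl 3,5-dioxohexanoate | COC(=O)CC(=O)CC(C)=O | intermediate
4 | methyl tetracosanoate | CCCCCCCCCCCCCCCCCCCCCCCC(=O)OC | starting material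
5 | methyl 3,5,7-trioxotriacontanoate | COC(=O)CC(=O)CC(=O)CC(=O)CCCCCCCCCCCCCCCCCCCCCCC | intermediate
6 | methyl 2-hydroxy-4,6-dioxo-2-tricosylcyclohexane-1-carboxylate (aldol carbinol, mixture of stereoisomers, not isolated) | COC(=O)C1C(=O)CC(=O)CC1(O)CCCCCCCCCCCCCCCCCCCCCCC | intermediate
7 | methyl 2,4-dihydroxy-6-tricosylbenzoate | COC(=O)c1c(O)cc(O)cc1CCCCCCCCCCCCCCCCCCCCCCC | intermediate
8 | methyl 2,4-dimethoxy-6-tricosylbenzoate | COC(=O)c1c(OC)cc(OC)cc1CCCCCCCCCCCCCCCCCCCCCCC | intermediate
9 | (2,4-dimethoxy-6-tricosylphenyl)methanol | OCc1c(OC)cc(OC)cc1CCCCCCCCCCCCCCCCCCCCCCC | intermediate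
10 | 2,4-dimethoxy-6-tricosylbenzaldehyde | O=Cc1c(OC)cc(OC)cc1CCCCCCCCCCCCCCCCCCCCCCC | intermediate
11 | 2,4-dimethoxy-6-tricosylphenyl formate | O=COc1c(OC)cc(OC)cc1CCCCCCCCCCCCCCCCCCCCCCC | intermediate
12 | 2,4-dimethoxy-6-tricosylphenol | CCCCCCCCCCCCCCCCCCCCCCCc1cc(OC)cc(OC)c1O | target

**Step count**

Total step count: 8. Longest linear sequence: 8 steps (1 → 3 → 5 → 7 → 8 → 9 → 10 → 11 → 12).

**Steps most likely to fail**

1. Step 3. The fold may go astray by Claisen closure of C6 onto the ester, by O-lactonisation before the aldol has taken place, or by loss of the ester group during aromatisation. The fallback runs the same fold on the free acid, whose carboxylate can neither accept a Claisen attack nor lactonise under the conditions. It sets out from 1 and 4. The dianion of 1 (LiN(iPr)2, THF) is acylated with 4 to give nonacosane-2,4,6-trione F1. The trianion of F1 (LiN(iPr)2, 3 equiv) is carboxylated at its terminal methyl with CO2 to give 3,5,7-trioxotriacontanoic acid F2. In aqueous acetate buffer (pH 5)/THF at rt, F2 should close by the C2-to-C7 aldol to 2,4-dihydroxy-6-tricosylbenzoic acid F3. Exhaustive methylation of F3 (Me2SO4, K2CO3, acetone, reflux) esterifies the acid and etherifies both phenols, and the route is rejoined at 8.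

2. Step 2. Proton transfer from the α-methylene of the fatty ester to the trianion, self-condensation of the ester and poor solubility of the C24 ester in cold THF may leave the acylation incomplete. The fallback changes the acyl donor to one that forms a stable chelated adduct and releases the acidic triketone only on quench. It sets out from 4, which with MeNHOMe·HCl and iPrMgCl (THF, −20 °C) should give N-methoxy-N-methyltetracosanamide F4. The trianion of 3 (LiN(iPr)2, 3.3 equiv, THF, 0 °C) is then acylated with F4 in near 1:1 ratio, and cold acidic quench returns to the route at 5.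

3. Step 1. Quenching of the dianion by the more acidic product, O-acylation and slow reaction of the carbonate may give low conversion. The fallback separates carboxylation from esterification. It sets out from 1, whose dianion (LiN(iPr)2, THF) is treated with CO2 at −78 °C to give, after cold acidification, 3,5-dioxohexanoic acid F5. Esterification of F5 with Me3SiCHN2 (1.0 equiv, MeOH/toluene, 0 °C) returns to the route at 3.

**Further compounds**

F1 | step 3 | nonacosane-2,4,6-trione | CC(=O)CC(=O)CC(=O)CCCCCCCCCCCCCCCCCCCCCCC
F2 | step 3 | 3,5,7-trioxotriacontanoic acid | OC(=O)CC(=O)CC(=O)CC(=O)CCCCCCCCCCCCCCCCCCCCCCC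
F3 | step 3 | 2,4-dihydroxy-6-tricosylbenzoic acid | OC(=O)c1c(O)cc(O)cc1CCCCCCCCCCCCCCCCCCCCCCC
F4 | step 2 | N-methoxy-N-methyltetracosanamide | CCCCCCCCCCCCCCCCCCCCCCCC(=O)N(C)OC
F5 | step 1 | 3,5-dioxohexanoic acid | CC(=O)CC(=O)CC(O)=O
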